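Ring B (C5, C6, C7, C8, C9, C10) is closed last, on a finished ring A, by forming the C9–C10 bond. Ionisation of a C10 tertiary chloride and capture of the cation by a tethered (Z)-allylsilane forms ring B, the C10 quaternary and C9 stereocentres, the trans fusion and the C8=C17 methylene in one operation. The step exploits the syn-axial pair C2–O/C19 of ring A: tied as a bridged γ-lactone, it locks the chair, shields the α face of C10 and holds C6 equatorial. The precursor is this bicyclic lactone carrying the complete C6–C15 chain, assembled by two Negishi couplings on a 1,1-dibromoalkene.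

Key step: step 14

Remark on numbering: C1–C20 are the labdane positions of the target (ring A: C1–C5, C10; ring B: C5–C10); α means the ring-A face that carries C19.
Assumption: step 12 may give both C10 epimers; both ionise to the same cation in step 14, and 19 and 20 are written as the epimer with chlorine β.

Step 1
Reactants: 1 5,6-dihydro-2H-pyran-2-one; 2 potassium trifluoro(prop-1-en-2-yl)borate
Product: 3 (4R)-4-(prop-1-en-2-yl)oxan-2-one
Conditions: [Rh(C8H12)2]PF6 (3 mol %), (R)-BINAP (3.3 mol %), toluene/H2O 20:1, 105 °C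
Reagents that add atoms: none
Why: Hayashi–Miyaura rhodium-catalysed asymmetric 1,4-addition of an alkenylboron reagent to an unsaturated lactone, in which the chiral bisphosphine–rhodium complex selects one face of the acceptor and sets C5 as the (4R) centre of 3; the (R) ligand is chosen because the (S) ligand gives the (S) adducts in the aryl series.

Step 2
Reactants: 3 (4R)-4-(prop-1-en-2-yl)oxan-2-one; 4 1-bromo-3-methylbut-2-ene
Product: 5 (3S,4R)-3-(3-methylbut-2-en-1-yl)-4-(prop-1-en-2-yl)oxan-2-one
Conditions: LiN(i-Pr)2, THF, −78 °C; then 4, DMPU, −78 → −20 °C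
Reagents that add atoms: none
Why: Alkylation of the lithium lactone enolate with a reactive allylic bromide, the prenyl group entering anti to the neighbouring isopropenyl group, although this α centre is re-enolised in step 3.

Step 3
Reactants: 5 (3S,4R)-3-(3-methylbut-2-en-1-yl)-4-(prop-1-en-2-yl)oxan-2-one
Product: 6 (3R,4S)-3-methyl-3-(3-methylbut-2-en-1-yl)-4-(prop-1-en-2-yl)oxan-2-one
Conditions: LiN(i-Pr)2, THF, −78 °C; MeI, −78 → −30 °C
Reagents that add atoms: iodomethane, CI
Why: Second enolate alkylation builds the quaternary C4 centre: the isopropenyl group next to the fully substituted enolate carbon stands pseudoaxial to avoid allylic strain and shields one face, so MeI attacks anti to it and the methyl group ends trans to isopropenyl, which is the cis relation of C19 and C6 needed in ring A.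

Step 4
Reactants: 6 (3R,4S)-3-methyl-3-(3-methylbut-2-en-1-yl)-4-(prop-1-en-2-yl)oxan-2-one
Product: 8 methyl (2R,3S)-3-(2-hydroxyethyl)-2,4-dimethyl-2-(3-methylbut-2-en-1-yl)pent-4-enoate, via potassium hydroxy carboxylate 7 (not isolated)
Conditions: KOH (1.05 equiv), MeOH/H2O, 40 °C; evaporate; MeI, DMF, 23 °C
Reagents that add atoms: potassium hydroxide, [K+].[OH-]; iodomethane, CI
Why: Saponification of the δ-lactone and SN2 O-methylation of the carboxylate salt free the C7 hydroxyl and fix C19 as its methyl ester without touching a stereocentre, the hindered α-quaternary ester being slow to relactonise.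

Step 5
Reactants: 8 methyl (2R,3S)-3-(2-hydroxyethyl)-2,4-dimethyl-2-(3-methylbut-2-en-1-yl)pent-4-enoate
Product: 9 methyl (2R,3S)-3-(2-bromoethyl)-2,4-dimethyl-2-(3-methylbut-2-en-1-yl)pent-4-enoate
Conditions: CBr4, PPh3, CH2Cl2, 0 °C
Reagents that add atoms: carbon tetrabromide, BrC(Br)(Br)Br
Why: Appel reaction of the primary alcohol, chosen because the bromide survives the peracid, periodate and aluminium steps and later serves as the organozinc precursor.

Step 6
Reactants: 9 methyl (2R,3S)-3-(2-bromoethyl)-2,4-dimethyl-2-(3-methylbut-2-en-1-yl)pent-4-enoate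
Product: 10 methyl (2R,3S)-3-(2-bromoethyl)-2-[(3,3-dimethyloxiran-2-yl)methyl]-2,4-dimethylpent-4-enoate
Conditions: mCPBA (1.05 equiv), NaHCO3, CH2Cl2, 0 °C
Reagents that add atoms: 3-chloroperoxybenzoic acid, OOC(=O)c1cccc(Cl)c1
Why: Prilezhaev epoxidation, selective for the electron-rich trisubstituted prenyl alkene over the hindered 1,1-disubstituted isopropenyl group; the new oxirane centre is formed unselectively and is removed in step 7.

Step 7
Reactants: 10 methyl (2R,3S)-3-(2-bromoethyl)-2-[(3,3-dimethyloxiran-2-yl)methyl]-2,4-dimethylpent-4-enoate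
Product: 11 methyl (2R,3S)-3-(2-bromoethyl)-2,4-dimethyl-2-(2-oxoethyl)pent-4-enoate
Conditions: H5IO6, THF/H2O, 0 → 23 °C
Reagents that add atoms: none
Why: Periodic acid opens the epoxide to the glycol and cleaves it (Malaprade-type cleavage), unmasking the C2 aldehyde and releasing acetone.

Step 8
Reactants: 11 methyl (2R,3S)-3-(2-bromoethyl)-2,4-dimethyl-2-(2-oxoethyl)pent-4-enoate
Product: 13 2-(2-bromoethyl)-1-methyl-3-methylidene-6-oxabicyclo[3.2.1]octan-7-one, via ring-A hydroxy ester 12 (not isolated)
Conditions: Me2AlCl (2.2 equiv), CH2Cl2, −78 → 23 °C; aqueous HCl work-up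
Reagents that add atoms: none
Why: Type 2 intramolecular carbonyl-ene reaction promoted by Me2AlCl closes ring A through a chair with the ester axial and the bromoethyl chain equatorial, in which the allylic methyl hydrogen can only be passed to an axial carbonyl oxygen, so the C2 alkoxide forms syn-axial to the C19 ester and acylates itself (intramolecular transesterification) to the bridged γ-lactone.

Step 9
Reactants: 14 methyl (2E)-3,7-dimethylocta-2,6-dienoate
Product: 15 methyl (2E)-3-methyl-6-oxohex-2-enoate
Conditions: O3, pyridine, CH2Cl2, −78 °C; then Me2S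
Reagents that add atoms: ozone, [O-][O+]=O
Why: Chemoselective ozonolysis of the electron-rich 6,7-alkene, the conjugated 2,3-alkene being deactivated by the ester.

Step 10
Reactants: 15 methyl (2E)-3-methyl-6-oxohex-2-enoate
Product: 16 methyl (2E)-7,7-dibromo-3-methylhepta-2,6-dienoate
Conditions: CBr4, PPh3, Zn dust, CH2Cl2, 0 → 23 °C
Reagents that add atoms: carbon tetrabromide, BrC(Br)(Br)Br
Why: Ramirez (Corey–Fuchs) dibromoolefination of the aldehyde; the carbon of CBr4 becomes C8.

Step 11
Reactants: 13 2-(2-bromoethyl)-1-methyl-3-methylidene-6-oxabicyclo[3.2.1]octan-7-one; 16 methyl (2E)-7,7-dibromo-3-methylhepta-2,6-dienoate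
Product: 18 methyl (2E,6Z)-7-bromo-3-methyl-9-(1-methyl-3-methylidene-7-oxo-6-oxabicyclo[3.2.1]octan-2-yl)nona-2,6-dienoate, via alkylzinc bromide 17 (not isolated)
Conditions: Zn dust (activated with BrCH2CH2Br and Me3SiCl), LiCl, THF, 50 °C; then 16 (1.5 equiv), PdCl2(DPEphos) (5 mol %), THF/DMF, 0 → 23 °C
Reagents that add atoms: none
Why: LiCl-promoted zinc insertion into the primary bromide and Negishi coupling that is trans-selective for 1,1-dibromoalkenes, because zerovalent palladium inserts into the less hindered C–Br bond trans to the alkyl group, so C7 ends trans to C11 and the (6Z) bromoalkene results.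

Step 12
Reactants: 18 methyl (2E,6Z)-7-bromo-3-methyl-9-(1-methyl-3-methylidene-7-oxo-6-oxabicyclo[3.2.1]octan-2-yl)nona-2,6-dienoate
Product: 19 methyl (2E,6Z)-7-bromo-9-(3-chloro-1,3-dimethyl-7-oxo-6-oxabicyclo[3.2.1]octan-2-yl)-3-methylnona-2,6-dienoate
Conditions: HCl (2 M in Et2O), CH2Cl2, −40 → 0 °C
Reagents that add atoms: hydrogen chloride, Cl
Why: Markovnikov hydrochlorination of the exocyclic 1,1-disubstituted alkene gives the tertiary C10 chloride and turns C20 into the methyl group, the bromoalkene and the enoate being too electron-poor to add HCl at low temperature; chloride is expected on the open β face, and the C10 configuration is erased in step 14 in any case.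

Step 13
Reactants: 19 methyl (2E,6Z)-7-bromo-9-(3-chloro-1,3-dimethyl-7-oxo-6-oxabicyclo[3.2.1]octan-2-yl)-3-methylnona-2,6-dienoate
Product: 20 methyl (2E,6Z)-9-(3-chloro-1,3-dimethyl-7-oxo-6-oxabicyclo[3.2.1]octan-2-yl)-3-methyl-7-[(trimethylsilyl)methyl]nona-2,6-dienoate
Conditions: Me3SiCH2ZnCl (from Me3SiCH2MgCl and ZnCl2, THF), Pd(P(t-Bu)3)2 (5 mol %), THF, 23 °C
Reagents that add atoms: (trimethylsilyl)methylzinc chloride, C[Si](C)(C)C[Zn]Cl
Why: Stereoretentive Negishi coupling of the (Z)-bromoalkene with the silylmethylzinc reagent gives the (6Z)-allylsilane (C17 cis to C11), the bulky electron-rich phosphine being chosen to avoid alkene isomerisation and the tertiary chloride being inert to zerovalent palladium.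

Step 14
Reactants: 20 methyl (2E,6Z)-9-(3-chloro-1,3-dimethyl-7-oxo-6-oxabicyclo[3.2.1]octan-2-yl)-3-methyl-7-[(trimethylsilyl)methyl]nona-2,6-dienoate
Product: 21 19,2-lactone 15-methyl ester of the target (trans-decalin with C8=C17)
Conditions: TiCl4 (3 equiv), 2,6-di-tert-butyl-4-methylpyridine, CH2Cl2, −78 °C
Reagents that add atoms: none
Why: TiCl4 abstracts chloride from C10 and the tertiary cation is attacked by C9 of the tethered allylsilane, after which the β-silyl cation at C8 loses Me3SiCl to leave the C8=C17 methylene (SE2' mode). The closest known reaction type is the Lewis acid-mediated tert-alkylation of allylsilanes by tertiary chlorides, run here as an allylsilane-terminated cation–olefin cyclisation. Ring B closes by 6-endo attack (C8 and C9 both become ring atoms) through a chair that gives the trans fusion. At C10 the lactone bridge fills the α face and C6 is equatorial, so C9 can only bond from the β face and C20 ends α, syn to C19; at C9 the (6Z) geometry (C7 trans to C11) and the chair place C11 equatorial, which gives the 9β hydrogen. The step needs ring closure to outrun E1 loss of the cation and protodesilylation, which the intramolecular six-ring closure, the low temperature and the hindered base should secure, and it needs the alkene to form only at C8=C17, which silicon secures.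

Step 15
Reactants: 21 19,2-lactone 15-methyl ester of the target
Product: 22 CNP0086784.5 (target hydroxy diacid)
Conditions: LiOH, THF/MeOH/H2O, 45 °C; then 1 M HCl to pH 3–4, 0 °C
Reagents that add atoms: lithium hydroxide, [Li+].[OH-]; water, O
Why: Saponification, in which hydroxide opens the strained bridged lactone by acyl–oxygen cleavage (retention at C2) and hydrolyses the methyl enoate; cold, mild acidification then gives the hydroxy diacid, whose relactonisation is disfavoured by the syn-axial C20 methyl group.

Compound list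
1 | 5,6-dihydro-2H-pyran-2-one | O=C1C=CCCO1 | starting material
2 | potassium trifluoro(prop-1-en-2-yl)borate | C=C(C)[B-](F)(F)F.[K+] | starting material
3 | (4R)-4-(prop-1-en-2-yl)oxan-2-one | CC(=C)[C@H]1CC(=O)OCC1 | intermediate
4 | 1-bromo-3-methylbut-2-ene (prenyl bromide) | CC(C)=CCBr | starting material
5 | (3S,4R)-3-(3-methylbut-2-en-1-yl)-4-(prop-1-en-2-yl)oxan-2-one (prenyl trans to isopropenyl) | CC(C)=CC[C@@H]1C(=O)OCC[C@H]1C(C)=C | intermediate
6 | (3R,4S)-3-methyl-3-(3-methylbut-2-en-1-yl)-4-(prop-1-en-2-yl)oxan-2-one (methyl trans to isopropenyl) | CC(C)=CC[C@@]1(C)C(=O)OCC[C@H]1C(C)=C | intermediate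
7 | potassium (2R,3S)-3-(2-hydroxyethyl)-2,4-dimethyl-2-(3-methylbut-2-en-1-yl)pent-4-enoate | CC(C)=CC[C@@](C)(C(=O)[O-])[C@@H](CCO)C(C)=C.[K+] | intermediate (not isolated)
8 | methyl (2R,3S)-3-(2-hydroxyethyl)-2,4-dimethyl-2-(3-methylbut-2-en-1-yl)pent-4-enoate | CC(C)=CC[C@@](C)(C(=O)OC)[C@@H](CCO)C(C)=C | intermediate
9 | methyl (2R,3S)-3-(2-bromoethyl)-2,4-dimethyl-2-(3-methylbut-2-en-1-yl)pent-4-enoate | CC(C)=CC[C@@](C)(C(=O)OC)[C@@H](CCBr)C(C)=C | intermediate
10 | methyl (2R,3S)-3-(2-bromoethyl)-2-[(3,3-dimethyloxiran-2-yl)methyl]-2,4-dimethylpent-4-enoate (both oxirane epimers) | CC1(C)OC1C[C@@](C)(C(=O)OC)[C@@H](CCBr)C(C)=C | intermediate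
11 | methyl (2R,3S)-3-(2-bromoethyl)-2,4-dimethyl-2-(2-oxoethyl)pent-4-enoate | O=CC[C@@](C)(C(=O)OC)[C@@H](CCBr)C(C)=C | intermediate
12 | methyl 2-(2-bromoethyl)-5-hydroxy-1-methyl-3-methylidenecyclohexane-1-carboxylate (ring A; hydroxyl and bromoethyl both cis to the ester) | BrCC[C@H]1C(=C)C[C@@H](O)C[C@@]1(C)C(=O)OC | intermediate (not isolated)
13 | 2-(2-bromoethyl)-1-methyl-3-methylidene-6-oxabicyclo[3.2.1]octan-7-one (ring A with the C19–O–C2 lactone bridge on the α face; bromoethyl equatorial, 5β-H) | BrCC[C@H]1C(=C)C[C@@H]2C[C@@]1(C)C(=O)O2 | intermediate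
14 | methyl (2E)-3,7-dimethylocta-2,6-dienoate (methyl geranate) | CC(C)=CCC/C(C)=C/C(=O)OC | starting material
15 | methyl (2E)-3-methyl-6-oxohex-2-enoate | O=CCC/C(C)=C/C(=O)OC | intermediate
16 | methyl (2E)-7,7-dibromo-3-methylhepta-2,6-dienoate | BrC(Br)=CCC/C(C)=C/C(=O)OC | intermediate
17 | [2-(1-methyl-3-methylidene-7-oxo-6-oxabicyclo[3.2.1]octan-2-yl)ethyl]zinc bromide | Br[Zn]CC[C@H]1C(=C)C[C@@H]2C[C@@]1(C)C(=O)O2 | intermediate (not isolated)
18 | methyl (2E,6Z)-7-bromo-3-methyl-9-(1-methyl-3-methylidene-7-oxo-6-oxabicyclo[3.2.1]octan-2-yl)nona-2,6-dienoate | Br/C(CC[C@H]1C(=C)C[C@@H]2C[C@@]1(C)C(=O)O2)=C\CC/C(C)=C/C(=O)OC | intermediate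
19 | methyl (2E,6Z)-7-bromo-9-(3-chloro-1,3-dimethyl-7-oxo-6-oxabicyclo[3.2.1]octan-2-yl)-3-methylnona-2,6-dienoate (C10 chlorine β, methyl α) | Br/C(CC[C@H]1[C@](C)(Cl)C[C@@H]2C[C@@]1(C)C(=O)O2)=C\CC/C(C)=C/C(=O)OC | intermediate
20 | methyl (2E,6Z)-9-(3-chloro-1,3-dimethyl-7-oxo-6-oxabicyclo[3.2.1]octan-2-yl)-3-methyl-7-[(trimethylsilyl)methyl]nona-2,6-dienoate | C[Si](C)(C)C/C(CC[C@H]1[C@](C)(Cl)C[C@@H]2C[C@@]1(C)C(=O)O2)=C\CC/C(C)=C/C(=O)OC | intermediate
21 | 19,2-lactone 15-methyl ester of the target (trans-decalin; C8=C17; C19, O–C2 and C20 all α; 5β-H, 9β-H; 13E) | C=C1CC[C@H]2[C@@](C)(C[C@@H]3C[C@@]2(C)C(=O)O3)[C@@H]1CC/C(C)=C/C(=O)OC | intermediate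
22 | CNP0086784.5, 2-hydroxylabda-8(17),13E-diene-15,19-dioic acid of the ent series (2-OH, C19 carboxyl and C20 methyl on the same face) | C=C1CC[C@H]2[C@@](C)(C[C@@H](O)C[C@@]2(C)C(=O)O)[C@@H]1CC/C(C)=C/C(=O)O | target

Total step count: 15. Longest linear sequence: 13 steps (steps 1–8 and 11–15); steps 9 and 10 make the side-chain fragment.

Steps most likely to fail

1. Step 14. After ionisation the cation may be lost by E1 elimination, or the allylsilane by protodesilylation, before the C9–C10 bond forms, because the C20 methyl group has to move into the position syn to the rigid lactone bridge. The fallback gives up the covalent bridge as the conformational lock and sets out from 20. K2CO3 in MeOH at 0 °C should open the lactone by methanolysis to the ring-opened hydroxy ester F1. TiCl4 with the same hindered base at −78 °C should then close ring B on the open ring A, where a titanium alkoxide chelated to the C19 ester holds the chair but lets the three syn-axial groups splay, to give the hydroxy dimethyl ester F2. LiSPr in HMPA at 23 °C should cleave both methyl esters by SN2 demethylation, and the fallback comes back to the route at 22.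

2. Step 8. Hydrogen transfer may go through the other chair, giving poor facial selectivity at C2 and an alcohol trans to the ester that cannot lactonise. The fallback moves the control of C2 from the ene transition state to a ketone reduction and sets out from 11. The cyclisation is run with the same Lewis acid and the trans alcohol F3 is taken on. Dess–Martin periodinane with NaHCO3 should oxidise it to the β,γ-unsaturated ketone F4. LiBH(s-Bu)3 at −78 °C should deliver hydride from the face opposite the axial ester to give 12, and catalytic DBU in toluene at 60 °C should close the lactone, so that the fallback comes back at 13.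

3. Step 13. The hindered trisubstituted bromoalkene may undergo slow oxidative addition or partial loss of alkene geometry during the second coupling. The fallback dispenses with silicon and sets out from 19. In HCO2H at 40 °C the tertiary chloride should ionise and the bromoalkene itself act as terminator (haloalkene-terminated cation–olefin cyclisation), C9 attacking C10 and the α-bromo cation being hydrolysed to the 8-oxo lactone F5, with the side chain equatorial after equilibration next to the ketone. Lombardo methylenation (Zn, CH2Br2, TiCl4, THF) should then give 21, where the fallback comes back to the route.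

Further compounds
F1 | step 14 | methyl (2E,6Z)-9-[2-chloro-4-hydroxy-6-(methoxycarbonyl)-2,6-dimethylcyclohexyl]-3-methyl-7-[(trimethylsilyl)methyl]nona-2,6-dienoate (ring-opened 20) | C[Si](C)(C)C/C(CC[C@H]1[C@](C)(Cl)C[C@@H](O)C[C@@]1(C)C(=O)OC)=C\CC/C(C)=C/C(=O)OC
F2 | step 14 | 15,19-dimethyl ester of 22 | C=C1CC[C@H]2[C@@](C)(C[C@@H](O)C[C@@]2(C)C(=O)OC)[C@@H]1CC/C(C)=C/C(=O)OC
F3 | step 8 | methyl 2-(2-bromoethyl)-5-hydroxy-1-methyl-3-methylidenecyclohexane-1-carboxylate, C2 epimer of 12 (hydroxyl trans to the ester) | BrCC[C@H]1C(=C)C[C@H](O)C[C@@]1(C)C(=O)OC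
F4 | step 8 | methyl 2-(2-bromoethyl)-1-methyl-3-methylidene-5-oxocyclohexane-1-carboxylate | BrCC[C@H]1C(=C)CC(=O)C[C@@]1(C)C(=O)OC
F5 | step 13 | 8-oxo analogue of 21 (ketone at C8 in place of the C8=C17 methylene) | O=C1CC[C@H]2[C@@](C)(C[C@@H]3C[C@@]2(C)C(=O)O3)[C@@H]1CC/C(C)=C/C(=O)OC
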